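Slowness showed first: the east run had made only 36.2% of product by 3.00 min. So I asked where product must end and how fast the gap to that end closes.

| flask | starting material | protic impurity | solid partner | remark | time |
|---|---|---|---|---|---|
| east | 0.20 mM | 0.014 mM | 1.1 equiv | run made earlier |  |
| north-east | 0.20 mM | 0.022 mM | 1.1 equiv | run made earlier |  |
| north | 0.20 mM | 0.010 mM | 0.55 equiv | run made earlier |  |
| flask | 0.20 mM | 0.0100 mM | 1.10 equiv |  | 4.0 min |

- east (time / min: starting material / %, product / %): 0.200: 84.6, 1.3; 0.667: 81.8, 3.3; 1.00: 77.8, 7.5; 2.00: 61.6, 24.8; 2.50: 55.6, 30.4; 3.00: 52.3, 36.2
- north-east (time / min: starting material / %, product / %): 0.250: 79.6, 0.4; 0.417: 80.1, 2.2; 0.667: 78.0, 3.8; 1.33: 68.4, 13.6; 2.00: 57.9, 23.5; 3.00: 49.2, 33.6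
- north (time / min: starting material / %, product / %): 0.667: 82.5, 2.1; 1.33: 78.2, 11.4; 2.00: 72.0, 14.3; 2.50: 67.8, 21.6; 3.00: 65.2, 22.6

(readings scatter by 1 percentage point)

- as a solid, counted per litre of solution: solid partner
- at the start none of the solid partner is in solution
- the reaction counts as stopped when no species that holds the starting material changes by six tenths of a point or more over the second half of the time

- at 4.0 min, what has stopped the reaction, if anything has (for what has run out or reacted, a solid counts together with what of it has only dissolved) (all of the starting material has reacted / it is still moving / forward and back rates have come level)
- share of the starting material used up at 4.0 min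
- product at 4.0 min, in percent of the starting material charged
- open intermediate at 4.0 min, in percent of the starting material charged
- amount of product if the flask were left three thousand times as long, in percent of the starting material charged

1. What had to be known well. With half the solid partner and 0.010 mM of impurity, the north run stood at 22.6% of product at 3.00 min, against 36.2% in the east run, so I took that charge to matter strongly; the flask has 1.10 equiv, as in the east run. Time mattered too: the east run gained 11 percentage points from 2.00 min to 3.00 min. The step in impurity from the east to the north-east run moved product at 3.00 min by 2.6 points, against a scatter of 1 point per reading.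

2. The end. The first starting-material readings of those two runs, at 0.200 min and 0.250 min, differed by 5 points, and their impurity charges by 4 points of the starting material. I read that as one starting material lost per impurity. This put my ceiling C on product at 93.0% for the east run and 95.0% for the flask.

3. The speed. In the east run, from 2.00 min to 3.00 min, the two readings had the gap C minus product shrinking with κ = 0.183 min⁻¹. This is the gap constant, which I treated as pseudo-first-order.

4. My reckoning. I gave the flask the east run's fractional gap at 3.00 min and closed it with κ up to 4.0 min. That gave 46.7% of product, still moving, and 95.0% in the end.

5. The forecast said: it is still moving, conversion 57%, product 47%, open intermediate 10%, and 98% in the end, holding that “dissolution of the solid seems to limit the rate”. Its final product stood above my 95.0%.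

6. The flask gave: it is still moving, conversion 55.7%, product 46.1%, open intermediate 4.54%, and 95.0% in the end.

    starting material ⇌ open intermediate (K = 0.114, k = 0.0260 s⁻¹)
    fresh partner → second intermediate (k = 0.0849 s⁻¹)
    open intermediate + second intermediate → product (k = 222 M⁻¹ s⁻¹)
    starting material + protic impurity → quenched substrate (k = 1950 M⁻¹ s⁻¹)
    solid partner ⇌ fresh partner, rate k5*(cs5 - [fresh partner]) while solid is left; crystals form when [fresh partner] > cs5 (solubility = 0.150 mM, k = 0.0326 s⁻¹)

The flask was not at rest: between 2.00 min and 4.0 min its largest share moved 21 points. Left ten times as long, conversion reached 96.9%, product 91.6% and open intermediate 0.343%, with 3.4 points of product still under the ceiling. Over that stretch the gap closed at 0.0736 min⁻¹, slower than κ.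

The same charge read at 6.0 min: κ, applied from the result at 4.0 min, gave 61.1% of product. The computed value was 58.3%.

The runs come from a simulation on assumed constants, and the scatter is random.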